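**Plan**
- Retrosynthesis: the phenol is masked as its acetate; the O3–acetyl and O4–cinnamoyl ester bonds are cut back to (3R,4S)-3,7-dimethylocta-1,6-diene-3,4-diol; then the C3–C4 bond between the fully substituted carbinol carbon and the secondary carbinol carbon is cut.
- Enabling feature: C3 carries the C1=C2 vinyl group, a methyl group and oxygen, and is bonded to the carbinol carbon C4. This is the retron of γ-attack of a γ,γ-disubstituted allylborane on an aldehyde; C1=C2 is the transposed allyl double bond and the C3–O bond is carried through the union as C3–B.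
- Forward: but-2-yn-1-ol → allenylboronate; hydroboration with (+)-diisopinocampheylborane; union with 4-methylpent-3-enal and oxidation → diol; O4 esterified with 4-acetoxycinnamic acid; O3 acetylated; phenolic acetate removed.
- Stereochemistry: C4 (S) from the isopinocampheyl groups (aldehyde Re face); C3 (R) from the allylborane geometry through a chair transition state and C–B oxidation with retention; the E-cinnamate comes with the purchased acid.

Key step: step 5

Remark: carbons are numbered as in 3,7-dimethylocta-1,6-diene (C1=C2 vinyl, C3 quaternary, C4 secondary carbinol). The target is the (3R,4S) isomer, i.e. the two oxygens are anti when C2–C3–C4–C5 is drawn zigzag. The borane from (−)-α-pinene is assumed to show the usual facial sense of diisopinocampheyl allylboranes (Re-face attack on the aldehyde); if the sense were opposite, the borane from (+)-α-pinene would be used.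

Step 1
Reactants: 1 but-2-yn-1-ol
Product: 2 but-2-yn-1-yl methyl carbonate
Conditions: ClCO2Me, pyridine, CH2Cl2, 0 °C to rt
Reagents that add atoms: methyl chloroformate, COC(=O)Cl
Why: Acylation of a primary propargylic alcohol by a chloroformate with pyridine is routine carbonate formation and installs the leaving group for the SN2′ borylation.

Step 2
Reactants: 2 but-2-yn-1-yl methyl carbonate
Product: 3 2-(buta-2,3-dien-2-yl)-4,4,5,5-tetramethyl-1,3,2-dioxaborolane
Conditions: B2pin2, CuCl/Xantphos (5 mol %), KOt-Bu (10 mol %), THF, rt
Reagents that add atoms: bis(pinacolato)diboron, CC1(C)OB(OC1(C)C)B1OC(C)(C)C(C)(C)O1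
Why: Copper(I)-catalysed γ-selective (SN2′) borylation of a propargylic carbonate: Cu–Bpin adds across the alkyne with boron on the methyl-bearing carbon, and β-elimination of the carbonate should give the 1,1-disubstituted allenylboronate.

Step 3
Reactants: 4 (−)-α-pinene
Product: 5 (+)-diisopinocampheylborane [(lIpc)2BH]
Conditions: BH3·SMe2 (1 equiv), 4 (2.2 equiv), THF, 0 °C; crystallised and collected under argon
Reagents that add atoms: borane–dimethyl sulfide, C[S+](C)[BH3-]
Why: Hydroboration of α-pinene stops at the dialkylborane and occurs on the face anti to the gem-dimethyl bridge; the slight excess of pinene and crystallisation should raise the enantiomeric purity of the reagent.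

Step 4
Reactants: 6 4-methylpent-3-en-1-ol
Product: 7 4-methylpent-3-enal
Conditions: Dess–Martin periodinane (1.2 equiv), CH2Cl2, 0 °C to rt; pentane, filtration, cold concentration; used at once as a toluene solution
Reagents that add atoms: none
Why: Dess–Martin oxidation of a primary alcohol stops at the aldehyde under nearly neutral conditions, which should keep the β,γ-double bond out of conjugation if the volatile aldehyde is kept cold and used directly.

Step 5
Reactants: 3 2-(buta-2,3-dien-2-yl)-4,4,5,5-tetramethyl-1,3,2-dioxaborolane; 5 (+)-diisopinocampheylborane; 7 4-methylpent-3-enal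
Product: 11 (3R,4S)-3,7-dimethylocta-1,6-diene-3,4-diol, via kinetic allylborane 8 (not isolated), via equilibrated allylborane 9 (not isolated), via borinate adduct 10 (not isolated)
Conditions: 3 + 5 (1.1 equiv each), toluene, 0 °C, 2 h, then 85 °C, 1.5 h; −78 °C, 7 (1.0 equiv), 4 h; then 3 M NaOH, 30% H2O2, THF, 0 °C to rt
Reagents that add atoms: hydrogen peroxide, OO
Why: The borane adds to the unsubstituted terminal C=C of the allene with boron on CH2 and hydrogen on the central carbon, and reversible 1,3-boratropic shifts at 85 °C should convert the first-formed allylborane 8 into the more stable isomer 9, in which the pinacolboryl group is trans to CH2B(Ipc)2. This γ,γ-disubstituted allylborane adds through its γ-carbon to the aldehyde in a closed six-membered chair transition state (Zimmerman–Traxler type), which forms the C3–C4 bond at the fully substituted carbon and moves the double bond to C1=C2. The closest known reaction type is the allene hydroboration/aldehyde allylboration sequence of γ-boryl allyl(diisopinocampheyl)boranes that leads to 2-methylbut-3-ene-1,2-diols, followed by stereoretentive oxidation of the tertiary C–B bond; no ring is closed. C4 is controlled by the isopinocampheyl groups from (−)-α-pinene, which should direct the allyl unit to the Re face of the aldehyde (4S); C3 is controlled by the reagent geometry, with the trans boryl group equatorial, CH3 axial and the aldehyde chain equatorial in the chair, which gives the anti arrangement that becomes 3R after oxidation with retention. The step needs a single geometric isomer of the allylborane (secured by equilibration before the aldehyde is added), no hydroboration of the trisubstituted alkene (the borane is consumed before 7 is added), and no second allyl transfer from the new tertiary allylic pinacol boronate (slow at −78 °C with the aldehyde limiting, and removed by the immediate oxidation).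

Step 6
Reactants: 11 (3R,4S)-3,7-dimethylocta-1,6-diene-3,4-diol; 12 (E)-4-acetoxycinnamic acid
Product: 13 (3R,4S)-3-hydroxy-3,7-dimethylocta-1,6-dien-4-yl (E)-3-(4-acetoxyphenyl)prop-2-enoate
Conditions: 12 (1.2 equiv), EDC·HCl (1.5 equiv), DMAP (0.2 equiv), CH2Cl2, 0 °C to rt
Reagents that add atoms: none
Why: Steglich esterification should acylate the secondary hydroxyl selectively because the tertiary allylic hydroxyl is far less reactive; the E-alkene of the acid and both stereocentres are not touched.

Step 7
Reactants: 13 (3R,4S)-3-hydroxy-3,7-dimethylocta-1,6-dien-4-yl (E)-3-(4-acetoxyphenyl)prop-2-enoate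
Product: 14 (3R,4S)-3-acetoxy-3,7-dimethylocta-1,6-dien-4-yl (E)-3-(4-acetoxyphenyl)prop-2-enoate
Conditions: Ac2O (5 equiv), DMAP (1 equiv), Et3N (6 equiv), CH2Cl2, rt to 40 °C
Reagents that add atoms: acetic anhydride, CC(=O)OC(C)=O
Why: DMAP-catalysed acetylation with excess anhydride is the standard way to acylate tertiary alcohols of the linalool type; the C3–O bond is not broken, so the configuration is kept, and the aryl acetate and cinnamate are inert.

Step 8
Reactants: 14 (3R,4S)-3-acetoxy-3,7-dimethylocta-1,6-dien-4-yl (E)-3-(4-acetoxyphenyl)prop-2-enoate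
Product: 15 (3R,4S)-3-acetoxy-3,7-dimethylocta-1,6-dien-4-yl (E)-3-(4-hydroxyphenyl)prop-2-enoate
Conditions: pyrrolidine (1.5 equiv), CH2Cl2, 0 °C; aq. NH4Cl
Reagents that add atoms: none
Why: Chemoselective aminolysis: the phenolic acetate, with its aryloxide leaving group, is far more reactive than the hindered tertiary alkyl acetate and the conjugated cinnamate, so only the phenol should be set free.

**Compound list**
1 | but-2-yn-1-ol | CC#CCO | starting material
2 | but-2-yn-1-yl methyl carbonate | CC#CCOC(=O)OC | intermediate
3 | 2-(buta-2,3-dien-2-yl)-4,4,5,5-tetramethyl-1,3,2-dioxaborolane | C=C=C(C)B1OC(C)(C)C(C)(C)O1 | intermediate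
4 | (−)-α-pinene, (1S,5S)-2,6,6-trimethylbicyclo[3.1.1]hept-2-ene | CC1=CC[C@H]2C[C@@H]1C2(C)C | starting material
5 | (+)-diisopinocampheylborane, (lIpc)2BH | B([C@H]1C[C@H]2C[C@@H]([C@@H]1C)C2(C)C)[C@H]1C[C@H]2C[C@@H]([C@@H]1C)C2(C)C | intermediate
6 | 4-methylpent-3-en-1-ol | CC(C)=CCCO | starting material
7 | 4-methylpent-3-enal | CC(C)=CCC=O | intermediate
8 | kinetic allylborane: bis(isopinocampheyl)[(2E)-3-(pinacolboryl)but-2-en-1-yl]borane, Bpin cis to CH2B(Ipc)2 | C/C(B1OC(C)(C)C(C)(C)O1)=C/CB([C@H]2C[C@H]3C[C@@H]([C@@H]2C)C3(C)C)[C@H]2C[C@H]3C[C@@H]([C@@H]2C)C3(C)C | intermediate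
9 | equilibrated allylborane: the (2Z) isomer of 8, Bpin trans to CH2B(Ipc)2 (CH3 outranks B, hence Z) | C/C(B1OC(C)(C)C(C)(C)O1)=C\CB([C@H]2C[C@H]3C[C@@H]([C@@H]2C)C3(C)C)[C@H]2C[C@H]3C[C@@H]([C@@H]2C)C3(C)C | intermediate
10 | borinate adduct: O-bis(isopinocampheyl)boryl ether of (3S,4S)-3,7-dimethyl-3-(pinacolboryl)octa-1,6-dien-4-ol (same spatial arrangement as the target; the C3 descriptor changes because boron ranks below carbon) | C=C[C@@](C)(B1OC(C)(C)C(C)(C)O1)[C@H](CC=C(C)C)OB([C@H]2C[C@H]3C[C@@H]([C@@H]2C)C3(C)C)[C@H]2C[C@H]3C[C@@H]([C@@H]2C)C3(C)C | intermediate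
11 | (3R,4S)-3,7-dimethylocta-1,6-diene-3,4-diol | C=C[C@@](C)(O)[C@H](CC=C(C)C)O | intermediate
12 | (E)-4-acetoxycinnamic acid | CC(=O)Oc1ccc(/C=C/C(=O)O)cc1 | starting material
13 | (3R,4S)-3-hydroxy-3,7-dimethylocta-1,6-dien-4-yl (E)-3-(4-acetoxyphenyl)prop-2-enoate | C=C[C@@](C)(O)[C@H](CC=C(C)C)OC(=O)/C=C/c1ccc(OC(C)=O)cc1 | intermediate
14 | (3R,4S)-3-acetoxy-3,7-dimethylocta-1,6-dien-4-yl (E)-3-(4-acetoxyphenyl)prop-2-enoate | C=C[C@@](C)(OC(C)=O)[C@H](CC=C(C)C)OC(=O)/C=C/c1ccc(OC(C)=O)cc1 | intermediate
15 | (3R,4S)-3-acetoxy-3,7-dimethylocta-1,6-dien-4-yl (E)-3-(4-hydroxyphenyl)prop-2-enoate | C=C[C@@](C)(OC(C)=O)[C@H](CC=C(C)C)OC(=O)/C=C/c1ccc(O)cc1 | target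

Total step count: 8. Longest linear sequence: 6 steps (steps 1, 2, 5, 6, 7, 8).

**Steps most likely to fail**

Step 5. The geometric equilibration of the allylborane may be incomplete before the aldehyde is added (giving the C3 epimer), facial control by the isopinocampheyl groups may be weak, or a second allyl transfer from the tertiary allylic boronate may occur. The fallback sets out from 7 and returns at 11.
- Addition of isopropenylmagnesium bromide to 7 (THF, −78 °C) should give racemic 2,6-dimethylhepta-1,5-dien-3-ol F1, still by forming the C3–C4 bond.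
- Sharpless kinetic resolution (Ti(Oi-Pr)4, L-(+)-diisopropyl tartrate, t-BuOOH 0.6 equiv, 4 Å sieves, CH2Cl2, −20 °C) should epoxidise the faster-reacting (S)-alcohol on its 1,1-disubstituted allylic alkene. The expected product is the erythro epoxy alcohol (2R,3S)-1,2-epoxy-2,6-dimethylhept-5-en-3-ol F2; the homoallylic trisubstituted alkene should be left.
- Excess dimethylsulfonium methylide (Me3S+ I−, n-BuLi, THF, −10 °C to rt) should open the epoxide at its CH2 group and eliminate dimethyl sulfide. This turns the epoxide CH2 into the C1=C2 vinyl group and gives 11.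

Step 7. Acylation of the hindered tertiary hydroxyl may be slow, and migration of the cinnamoyl group from O4 to O3 followed by acetylation of the freed secondary hydroxyl may compete. The fallback sets out from 11 and returns at 14.
- The secondary hydroxyl is silylated selectively (TESCl, imidazole, DMF, 0 °C) to (3R,4S)-3,7-dimethyl-4-(triethylsilyloxy)octa-1,6-dien-3-ol F3.
- The tertiary hydroxyl is acetylated with no migrating acyl group present (Ac2O, DMAP, Et3N, 40 °C) to (3R,4S)-3,7-dimethyl-4-(triethylsilyloxy)octa-1,6-dien-3-yl acetate F4.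
- Buffered desilylation (HF·pyridine, THF/pyridine, 0 °C) should give (3R,4S)-4-hydroxy-3,7-dimethylocta-1,6-dien-3-yl acetate F5.
- F5 is esterified at once with 12 under Yamaguchi conditions (2,4,6-trichlorobenzoyl chloride, Et3N, then DMAP, toluene, 0 °C), to outrun the downhill acetyl shift, and gives 14.

Step 6. Acylation of the secondary carbinol next to the quaternary carbon by the activated cinnamic acid may be slow, with rearrangement of the activated acid to the N-acylurea and DMAP-mediated acetyl transfer from the aryl acetate competing. The fallback sets out from 11 and returns at 13.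
- The secondary hydroxyl is acylated with the small diethylphosphonoacetic acid (EDC, DMAP cat., CH2Cl2) to (3R,4S)-3-hydroxy-3,7-dimethylocta-1,6-dien-4-yl 2-(diethoxyphosphoryl)acetate F6.
- A Horner–Wadsworth–Emmons olefination with 4-acetoxybenzaldehyde (LiCl, i-Pr2NEt, MeCN, rt) should then build the E-cinnamate on the substrate and give 13.

**Further compounds**
F1 | step 5 | rac-2,6-dimethylhepta-1,5-dien-3-ol | C=C(C)C(O)CC=C(C)C
F2 | step 5 | (2R,3S)-1,2-epoxy-2,6-dimethylhept-5-en-3-ol | C1[C@@](C)(O1)[C@H](CC=C(C)C)O
F3 | step 7 | (3R,4S)-3,7-dimethyl-4-(triethylsilyloxy)octa-1,6-dien-3-ol | C=C[C@@](C)(O)[C@H](CC=C(C)C)O[Si](CC)(CC)CC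
F4 | step 7 | (3R,4S)-3,7-dimethyl-4-(triethylsilyloxy)octa-1,6-dien-3-yl acetate | C=C[C@@](C)(OC(C)=O)[C@H](CC=C(C)C)O[Si](CC)(CC)CC
F5 | step 7 | (3R,4S)-4-hydroxy-3,7-dimethylocta-1,6-dien-3-yl acetate | C=C[C@@](C)(OC(C)=O)[C@H](CC=C(C)C)O
F6 | step 6 | (3R,4S)-3-hydroxy-3,7-dimethylocta-1,6-dien-4-yl 2-(diethoxyphosphoryl)acetate | C=C[C@@](C)(O)[C@H](CC=C(C)C)OC(=O)CP(=O)(OCC)OCC
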